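Readings and results stem from a simulated flask with constants of no real substance; scatter was added.

Slowness was the first thing I read: after 25.0 min the ash run had made 20.4 % of product, and larch, with less substrate, 29.2 %.

all flasks: gas phase 0.45 mM (held)
- larch: substrate 5 mM; free catalyst 50 µM; run made earlier
- ash: substrate 20 mM; free catalyst 50 µM; run made earlier
- cedar: substrate 10 mM; free catalyst 25 µM; run made earlier
- flask: substrate 10 mM; free catalyst 50 µM; time 20 min

- larch (time / min: product / %, substrate / %): 1.50: 2.8, 96.8; 5.00: 11.0, 90.1; 8.00: 16.7, 84.1; 12.0: 20.5, 79.1; 20.0: 27.8, 72.6; 25.0: 29.2, 69.6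
- ash (time / min: product / %, substrate / %): 2.00: 3.0, 97.2; 3.00: 3.2, 95.8; 5.00: 6.3, 94.6; 8.00: 7.8, 91.1; 15.0: 14.1, 86.1; 25.0: 20.4, 80.2
- cedar (time / min: product / %, substrate / %): 2.00: 2.7, 98.2; 4.00: 5.0, 94.4; 6.00: 7.6, 92.0; 12.0: 13.6, 85.8; 25.0: 22.3, 78.2

(each reading ± 0.5 percentage points)

- at the start none of the gas phase is in solution

* product at 20 min, in percent of the substrate charged
* the change that raises the amount of product at 20 min, in percent of the substrate charged most ("none" if none brings more than 2 percentage points) (Tuesday's / Monday's / Sunday's / none)
* amount of product at 20 min, in percent of the substrate charged, after Tuesday's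

- Tuesday's: doubling the amount of free catalyst, all else as stated
- Monday's: doubling the transfer coefficient of the gas phase, all else as stated
- Sunday's: doubling the saturation concentration of gas phase, all else as stated

1. Larch, the flask and ash stand in steps of two in [substrate], each twice the one before, at equal [free catalyst]. I therefore took the percent product to fall by one factor per doubling of substrate. At 25.0 min that factor was 0.836.

2. The product column of larch at 20.0 min, 27.8 %, times this factor gave 23.2 % for the flask.

3. The substrate column, read as percent lost in the same way, gave 22.1 %. These are other readings of the same runs, so the gap of 1.1 percentage points tests the scatter of 0.5 points, not the power law. I committed to the middle, 22.7 %.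

4. Cedar has the flask's [substrate] and half its [free catalyst]. The flask's value at 25.0 min by the same law, 24.4 %, over cedar's 22.3 %, is 1.09. This is the catalyst return: the factor by which doubling the free catalyst multiplies percent product, with substrate, gas phase and time held, here a reading at 25.0 min that carries the scatter.

5. Tuesday's therefore came to 24.8 % in my reckoning, a gain of 2.1 points. No run moved the gas, so the readings gave me neither Monday's, which doubles the transfer coefficient, nor Sunday's, which doubles the saturation concentration, and I backed Sunday's by judgement.

6. The forecast said 26 % (range 23 % to 30 %), 33 % after Tuesday's, more than my figure, and Sunday's as best, since it "relieves both resistances".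

7. The flask gave 22.6 %, and 24.6 % after Tuesday's; Sunday's was best, with a gain of 18 points against 5.8 points for Monday's.

    gas phase ⇌ dissolved gas, rate k1*(csat - [dissolved gas]) (kL = 0.765 min⁻¹)
    substrate + dissolved gas + free catalyst → free catalyst + product (k = 68100 M⁻² s⁻¹)
    dissolved gas + free catalyst → spent catalyst A (k = 7.41 M⁻¹ min⁻¹)
    2 free catalyst → spent catalyst B (k = 3940 M⁻¹ min⁻¹)

In the flask, free catalyst pairing with itself (second-order deactivation) had a first half-life by this step alone of 2.54 min, shorter than the 20 min of the run. At 20.0 min the flask held 11.0 % free catalyst beside 88.1 % spent catalyst B and 0.931 % spent catalyst A. The catalyst return turned 22.6 % into 24.6 % for Tuesday's, which gave 24.6 %. Applied over 0.766 doublings, it gave 24.3 % for the neighbour flask with 0.085 mM of free catalyst, which gave 24.2 %.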